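**Retrosynthetic overview**
- The C5 carbinol comes from hydride addition to a 4(15)-en-5-one; the 2,3-epoxide is put in at that enone stage, when C2=C3 is the only non-deactivated olefin.
- The enone comes from a singlet-oxygen ene reaction (C5–O bond) on a 1β,10α-epoxy-germacra-2Z,4E-diene.
- The ten-membered ring comes from photochemical 6π ring opening of a trans-fused eudesma-1,3-diene, with the E,Z,E-triene epoxidised in the same flask.
- The C8 angelate comes from a light-driven, copper-mediated C–H acyloxylation relayed from C13 of the lactone; the relay arm is then eliminated to the α-methylene lactone.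
- Ring order: rings A and B and the trans-lactone (C6, C7) are bought in (−)-α-santonin; ring A becomes the diene, then the ten-membered ring forms, then the two oxiranes.

Assumption: the SMILES is read as (1R,2S,3S,5R,6S,7R,8S,10R), i.e. 8α-angeloyloxy-1β,10α:2α,3α-diepoxy-5α-hydroxygermacra-4(15),11(13)-dien-12,6α-olide with H7α; the C4 methyl of the tetrahydro and enone intermediates is drawn equatorial (4α), its epimer serving equally because C4 is planarised at the triflate stage.

**Route**

Step 1
Reactants: 1 (−)-α-santonin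
Product: 2 α-tetrahydrosantonin (3-oxo-4α-methyl-5αH,11βH-eudesman-12,6α-olide)
Conditions: H2 (1 atm), 10% Pd/C, EtOAc–AcOH (9:1), rt; recrystallise
Reagents that add atoms: none
Why: heterogeneous hydrogenation saturates both ring-A olefins, delivering hydrogen syn to the α-face opposite the angular C10 methyl, so C5 becomes 5αH (trans-decalin) and the C4 methyl settles equatorial through the enol.

Step 2
Reactants: 2 α-tetrahydrosantonin
Product: 4 3-oxo-5αH,11βH-eudesm-1-en-12,6α-olide, via trimethylsilyl enol ether 3 (not isolated)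
Conditions: LiN(iPr)2 (1.1 equiv), Me3SiCl, THF, −78 °C; then Pd(OAc)2 (1.05 equiv), MeCN, rt
Reagents that add atoms: none
Why: Saegusa–Ito dehydrogenation, in which kinetic deprotonation at the C2 methylene (the ketone is far more acidic than the lactone α-CH) fixes the position of the new C1=C2 bond; no stereocentre is made.

Step 3
Reactants: 4 3-oxo-5αH,11βH-eudesm-1-en-12,6α-olide
Product: 5 3-(trifluoromethylsulfonyloxy)-5αH,11βH-eudesma-1,3-dien-12,6α-olide
Conditions: KN(SiMe3)2 (1.1 equiv), THF, −78 °C; then PhNTf2, −78 to 0 °C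
Reagents that add atoms: N-phenylbis(trifluoromethanesulfonimide), O=S(=O)(N(c1ccccc1)S(=O)(=O)C(F)(F)F)C(F)(F)F
Why: enol triflate formation by α′-deprotonation of the enone at C4 (C10 is quaternary, so no γ-deprotonation can compete) and O-triflation of the cross-conjugated dienolate.

Step 4
Reactants: 5 dienyl triflate
Product: 6 5αH,11βH-eudesma-1,3-dien-12,6α-olide
Conditions: Pd(OAc)2 (5 mol%), PPh3 (10 mol%), HCO2H, nBu3N, DMF, 60 °C
Reagents that add atoms: none
Why: palladium-catalysed formate reduction of the vinyl triflate (oxidative addition, decarboxylation of formate, C–H reductive elimination) leaves the homoannular 1,3-diene and the trans ring fusion untouched.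

Step 5
Reactants: 6 5αH,11βH-eudesma-1,3-dien-12,6α-olide
Product: 9 5αH-eudesma-1,3,11(13)-trien-12,6α-olide, via 11-phenylselenide 7 (not isolated), via selenoxide 8 (not isolated)
Conditions: LiN(iPr)2 (1.2 equiv), THF, −78 °C; PhSeBr; then NaIO4, NaHCO3, THF–MeOH–H2O, 0 °C to rt
Reagents that add atoms: none
Why: α-selenenylation of the lactone enolate and selenoxide syn-elimination, which in a trans-fused lactone engages only the C13 methyl hydrogens (H7 is anti to selenium) and so gives the exocyclic methylene; periodate is used because peracid-type oxidants would attack the diene.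

Step 6
Reactants: 9 5αH-eudesma-1,3,11(13)-trien-12,6α-olide; 10 N-hydroxyphthalimide
Product: 11 13-(phthalimidooxy)-5αH,11βH-eudesma-1,3-dien-12,6α-olide
Conditions: 10 (1.5 equiv), Et3N (0.3 equiv), MeCN, 40 °C
Reagents that add atoms: N-hydroxyphthalimide (10), O=C1c2ccccc2C(=O)N1O
Why: oxa-Michael addition to the α-methylene lactone, with the enolate protonated to the thermodynamically preferred 11βH epimer, so the new CH2O arm is α (pseudo-equatorial), the C11 configuration of santonin.

Step 7
Reactants: 11 13-(phthalimidooxy)-5αH,11βH-eudesma-1,3-dien-12,6α-olide; 12 angelic acid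
Product: 13 8α-angeloyloxy-13-hydroxy-5αH,11βH-eudesma-1,3-dien-12,6α-olide
Conditions: Cu(MeCN)4PF6 (10 mol%), 2,9-bis(4-methoxyphenyl)-1,10-phenanthroline (22 mol%), 12 (3 equiv), degassed MeCN, 530 nm LEDs, rt
Reagents that add atoms: angelic acid (12), C/C=C(/C)C(=O)O
Why: Proposed new method: the photoexcited bis(phenanthroline) complex of monovalent copper reduces the N-alkoxyphthalimide, N–O fragmentation gives the C13 alkoxy radical, this abstracts the equatorial H8α through a six-membered transition state (the α-oriented arm is anti to C6–H and no other C–H lies in 1,5-range), and the C8 radical is captured by the divalent copper angelate formed in the same electron transfer, C–O reductive elimination from trivalent copper taking place on the equatorial α-face because the β-face is blocked by the syn-axial C10 methyl, which sets C8 as 8α with phthalimide as the only by-product; the closest known chemistry is 1,5-hydrogen transfer of alkoxy radicals released from N-alkoxyphthalimides under photoredox conditions combined with copper-mediated radical C–O coupling of the Kharasch–Sosnovsky kind.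

Step 8
Reactants: 13 8α-angeloyloxy-13-hydroxy-5αH,11βH-eudesma-1,3-dien-12,6α-olide
Product: 15 8α-angeloyloxy-5αH-eudesma-1,3,11(13)-trien-12,6α-olide, via 13-mesylate 14 (not isolated)
Conditions: MeSO2Cl (1.2 equiv), Et3N (4 equiv), CH2Cl2, 0 °C to rt
Reagents that add atoms: none
Why: sulfonylation of the primary alcohol and E1cB β-elimination through the lactone enolate restore the α-methylene lactone under amine-only conditions that do not isomerise the angelate to the tiglate.

Step 9
Reactants: 15 8α-angeloyloxy-5αH-eudesma-1,3,11(13)-trien-12,6α-olide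
Product: 17 (2Z,4E)-8α-angeloyloxy-1β,10α-epoxygermacra-2,4,11(13)-trien-12,6α-olide, via triene 16 (not isolated)
Conditions: hν (300 nm), Et2O, −78 °C, to the photostationary state; then DMDO in acetone (1 equiv on triene), −78 to −40 °C; recovered 15 is recycled
Reagents that add atoms: dimethyldioxirane, CC1(C)OO1
Why: photochemical conrotatory 6π-electrocyclic ring opening of the trans-fused cyclohexadiene cleaves C5–C10 to the (1(10)E,2Z,4E)-cyclodecatriene (the classical opening of the santonin-derived diene), and its strained, most electron-rich 1(10) olefin is epoxidised on the exposed outer face before thermal disrotatory reclosure, the β-disposed C14 methyl of the nascent conformer giving the 1β,10α (1R,10R) trans-epoxide.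

Step 10
Reactants: 17 (2Z,4E)-8α-angeloyloxy-1β,10α-epoxygermacra-2,4,11(13)-trien-12,6α-olide
Product: 20 (2Z)-8α-angeloyloxy-1β,10α-epoxy-5-oxogermacra-2,4(15),11(13)-trien-12,6α-olide, via 5-hydroperoxide 18 (not isolated), via 5-peroxyacetate 19 (not isolated)
Conditions: O2, tetraphenylporphyrin (1 mol%), CH2Cl2, 590 nm LEDs, −40 °C; then Ac2O, pyridine, DMAP (cat.), 0 °C
Reagents that add atoms: dioxygen, O=O
Why: Schenck ene reaction of photosensitised singlet oxygen at C4=C5, the only olefin with abstractable allylic hydrogens (C15 on the disubstituted side; H6 lies in the olefin plane and C2=C3 has none), forms the C5–O bond and moves the double bond to C4=C15, and Kornblum–DeLaMare dehydration of the peroxyacetate gives the enone, so the C5 configuration of 18 does not matter.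

Step 11
Reactants: 20 (2Z)-8α-angeloyloxy-1β,10α-epoxy-5-oxogermacra-2,4(15),11(13)-trien-12,6α-olide
Product: 21 8α-angeloyloxy-1β,10α:2α,3α-diepoxy-5-oxogermacra-4(15),11(13)-dien-12,6α-olide
Conditions: DMDO (3 equiv), acetone–CH2Cl2, 0 °C to rt
Reagents that add atoms: dimethyldioxirane, CC1(C)OO1
Why: electrophilic epoxidation picks the cis-disubstituted C2=C3 bond because C4=C15, the lactone methylene and the angelate are each conjugated to a carbonyl group, and it goes to the α-face, away from the 1,10-epoxide oxygen and the C14 methyl on the β-face, giving the 2α,3α (2S,3S) oxirane anti to the first.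

Step 12
Reactants: 21 8α-angeloyloxy-1β,10α:2α,3α-diepoxy-5-oxogermacra-4(15),11(13)-dien-12,6α-olide
Product: 22 8α-angeloyloxy-1β,10α:2α,3α-diepoxy-5α-hydroxygermacra-4(15),11(13)-dien-12,6α-olide (CNP0038366.2)
Conditions: NaBH4 (1 equiv), CeCl3·7H2O (1.1 equiv), MeOH–THF, −78 °C
Reagents that add atoms: none
Why: Luche 1,2-reduction of the exo-methylene ketone, with hydride attacking the peripheral face of the C5 carbonyl, whose oxygen sits in the inward α-position formerly held by H5, so the hydroxyl ends up 5α (5R), cis to the C6 oxygen, while the conjugated ester and lactone survive at −78 °C.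

**Compound list**

1 | (−)-α-santonin | C[C@@H]1C(=O)O[C@H]2[C@H]1CC[C@@]3(C)C=CC(=O)C(C)=C23 | starting material
2 | α-tetrahydrosantonin (3-oxo-4α-methyl-5αH,11βH-eudesman-12,6α-olide) | C[C@@H]1C(=O)O[C@H]2[C@H]1CC[C@@]3(C)CCC(=O)[C@@H](C)[C@H]23 | intermediate
3 | 3-trimethylsilyloxy-5αH,11βH-eudesm-2-en-12,6α-olide (not isolated) | C[C@@H]1C(=O)O[C@H]2[C@H]1CC[C@@]3(C)CC=C(O[Si](C)(C)C)[C@@H](C)[C@H]23 | intermediate
4 | 3-oxo-5αH,11βH-eudesm-1-en-12,6α-olide | C[C@@H]1C(=O)O[C@H]2[C@H]1CC[C@@]3(C)C=CC(=O)[C@@H](C)[C@H]23 | intermediate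
5 | 3-(trifluoromethylsulfonyloxy)-5αH,11βH-eudesma-1,3-dien-12,6α-olide | C[C@@H]1C(=O)O[C@H]2[C@H]1CC[C@@]3(C)C=CC(OS(=O)(=O)C(F)(F)F)=C(C)[C@H]23 | intermediate
6 | 5αH,11βH-eudesma-1,3-dien-12,6α-olide | C[C@@H]1C(=O)O[C@H]2[C@H]1CC[C@@]3(C)C=CC=C(C)[C@H]23 | intermediate
7 | 11β-phenylseleno-5αH-eudesma-1,3-dien-12,6α-olide (not isolated) | C[C@]1([Se]c4ccccc4)C(=O)O[C@H]2[C@H]1CC[C@@]3(C)C=CC=C(C)[C@H]23 | intermediate
8 | selenoxide of 7 (not isolated) | C[C@]1([Se](=O)c4ccccc4)C(=O)O[C@H]2[C@H]1CC[C@@]3(C)C=CC=C(C)[C@H]23 | intermediate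
9 | 5αH-eudesma-1,3,11(13)-trien-12,6α-olide | C=C1C(=O)O[C@H]2[C@H]1CC[C@@]3(C)C=CC=C(C)[C@H]23 | intermediate
10 | N-hydroxyphthalimide | O=C1c2ccccc2C(=O)N1O | starting material
11 | 13-(phthalimidooxy)-5αH,11βH-eudesma-1,3-dien-12,6α-olide | O=C1c2ccccc2C(=O)N1OC[C@@H]1C(=O)O[C@H]2[C@H]1CC[C@@]3(C)C=CC=C(C)[C@H]23 | intermediate
12 | angelic acid ((Z)-2-methylbut-2-enoic acid) | C/C=C(/C)C(=O)O | starting material
13 | 8α-angeloyloxy-13-hydroxy-5αH,11βH-eudesma-1,3-dien-12,6α-olide | OC[C@@H]1C(=O)O[C@H]2[C@H]1[C@@H](OC(=O)/C(C)=C\C)C[C@@]3(C)C=CC=C(C)[C@H]23 | intermediate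
14 | 13-methanesulfonate of 13 (not isolated) | CS(=O)(=O)OC[C@@H]1C(=O)O[C@H]2[C@H]1[C@@H](OC(=O)/C(C)=C\C)C[C@@]3(C)C=CC=C(C)[C@H]23 | intermediate
15 | 8α-angeloyloxy-5αH-eudesma-1,3,11(13)-trien-12,6α-olide | C=C1C(=O)O[C@H]2[C@H]1[C@@H](OC(=O)/C(C)=C\C)C[C@@]3(C)C=CC=C(C)[C@H]23 | intermediate
16 | (1(10)E,2Z,4E)-8α-angeloyloxygermacra-1(10),2,4,11(13)-tetraen-12,6α-olide (not isolated) | C=C1C(=O)O[C@H]2[C@H]1[C@@H](OC(=O)/C(C)=C\C)C/C(C)=C/C=C\C(C)=C\2 | intermediate
17 | (2Z,4E)-8α-angeloyloxy-1β,10α-epoxygermacra-2,4,11(13)-trien-12,6α-olide | C=C1C(=O)O[C@H]2[C@H]1[C@@H](OC(=O)/C(C)=C\C)C[C@@]1(C)O[C@@H]1/C=C\C(C)=C\2 | intermediate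
18 | (2Z)-8α-angeloyloxy-1β,10α-epoxy-5β-hydroperoxygermacra-2,4(15),11(13)-trien-12,6α-olide (not isolated) | C=C1C(=O)O[C@H]2[C@H]1[C@@H](OC(=O)/C(C)=C\C)C[C@@]1(C)O[C@@H]1/C=C\C(=C)[C@@H]2OO | intermediate
19 | 5-peroxyacetate of 18 (not isolated) | C=C1C(=O)O[C@H]2[C@H]1[C@@H](OC(=O)/C(C)=C\C)C[C@@]1(C)O[C@@H]1/C=C\C(=C)[C@@H]2OOC(C)=O | intermediate
20 | (2Z)-8α-angeloyloxy-1β,10α-epoxy-5-oxogermacra-2,4(15),11(13)-trien-12,6α-olide | C=C1C(=O)O[C@H]2[C@H]1[C@@H](OC(=O)/C(C)=C\C)C[C@@]1(C)O[C@@H]1/C=C\C(=C)C2=O | intermediate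
21 | 8α-angeloyloxy-1β,10α:2α,3α-diepoxy-5-oxogermacra-4(15),11(13)-dien-12,6α-olide | C=C1C(=O)O[C@H]2[C@H]1[C@@H](OC(=O)/C(C)=C\C)C[C@@]1(C)O[C@@H]1[C@H]1O[C@H]1C(=C)C2=O | intermediate
22 | CNP0038366.2, 8α-angeloyloxy-1β,10α:2α,3α-diepoxy-5α-hydroxygermacra-4(15),11(13)-dien-12,6α-olide | C=C1C(=O)O[C@H]2[C@H]1[C@@H](OC(=O)/C(C)=C\C)C[C@@]1(C)O[C@@H]1[C@H]1O[C@H]1C(=C)[C@H]2O | target

**Step count and risks**

Total steps: 12. Longest linear sequence: 12 steps (1 to 22); 10 and 12 are bought.

Most likely to fail: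

1. Step 7 (proposed C8–H angeloyloxylation). The C13 alkoxy radical may lose formaldehyde by β-scission, divalent copper may oxidise the C8 radical to an olefin instead of coupling it, and 11 may revert by retro-Michael loss of the N-oxyphthalimide. The fallback uses known chemistry, sets out from 9 and returns at 15. Copper-catalysed conjugate borylation of 9 (CuCl, NaOtBu, B2pin2, MeOH, THF) gives the 13-pinacolboronate F1, which NaBO3·4H2O oxidises to the 13-alcohol F2 (11βH). Exchange with tert-butyl nitrite gives the 13-nitrite F3. Barton nitrite photolysis (350 nm) in O2-saturated solution moves the oxidation to C8 and gives the 8α-nitrate F4, and Zn/AcOH reduces it to the 8α,13-diol F5. MeSO2Cl/Et3N at −40 °C sulfonylates only the primary hydroxyl to the 13-mesylate F6, which eliminates in the flask to the 8α-hydroxy α-methylene lactone F7. Yamaguchi esterification of F7 with 12 (2,4,6-trichlorobenzoyl chloride, Et3N, DMAP, toluene) gives 15.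

2. Step 9 (ring opening and trapping). The photostationary state may hold little triene, the triene recloses thermally to a cis-fused diene, and DMDO may not distinguish the 1(10) olefin from the 4,5 olefin or from unreacted 15. The fallback sets out from 15 and returns at 16. The irradiation is run in a closed loop through a cooled column of AgNO3 on silica, which holds back the strained E-olefinic triene as its silver nitrate complex F8 and sends unchanged 15 back to the lamp, the usual way to drive a photoequilibrium that contains a trans-cycloalkene. The column is washed, 16 is released at −40 °C with cold aqueous NaCl/NH3 into Et2O, and the diene-free solution is epoxidised with DMDO as in step 9.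

3. Step 12 (configuration at C5). If the enone relaxes to a conformer with the carbonyl oxygen on the β-side, peripheral hydride attack gives the wrong epimer. The fallback sets out from 21 and returns at 22. The reduction is kept, and the 5β-alcohol F9 (5-epi-22) is inverted by SN2: Mitsunobu reaction (ClCH2CO2H, PPh3, diisopropyl azodicarboxylate, toluene, 0 °C) gives the 5α-chloroacetate F10, and thiourea/NaHCO3 in EtOH removes the chloroacetyl group without touching the angelate or the lactone, giving 22.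

**Further compounds**

F1 | step 7 | 13-(pinacolboryl)-5αH,11βH-eudesma-1,3-dien-12,6α-olide | CC1(C)OB(C[C@@H]2C(=O)O[C@H]3[C@H]2CC[C@@]4(C)C=CC=C(C)[C@H]34)OC1(C)C
F2 | step 7 | 13-hydroxy-5αH,11βH-eudesma-1,3-dien-12,6α-olide | OC[C@@H]1C(=O)O[C@H]2[C@H]1CC[C@@]3(C)C=CC=C(C)[C@H]23
F3 | step 7 | 13-nitrite ester of F2 | O=NOC[C@@H]1C(=O)O[C@H]2[C@H]1CC[C@@]3(C)C=CC=C(C)[C@H]23
F4 | step 7 | 13-hydroxy-8α-nitrooxy-5αH,11βH-eudesma-1,3-dien-12,6α-olide | OC[C@@H]1C(=O)O[C@H]2[C@H]1[C@@H](O[N+](=O)[O-])C[C@@]3(C)C=CC=C(C)[C@H]23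
F5 | step 7 | 8α,13-dihydroxy-5αH,11βH-eudesma-1,3-dien-12,6α-olide | OC[C@@H]1C(=O)O[C@H]2[C@H]1[C@@H](O)C[C@@]3(C)C=CC=C(C)[C@H]23
F6 | step 7 | 13-methanesulfonate of F5 | CS(=O)(=O)OC[C@@H]1C(=O)O[C@H]2[C@H]1[C@@H](O)C[C@@]3(C)C=CC=C(C)[C@H]23
F7 | step 7 | 8α-hydroxy-5αH-eudesma-1,3,11(13)-trien-12,6α-olide | C=C1C(=O)O[C@H]2[C@H]1[C@@H](O)C[C@@]3(C)C=CC=C(C)[C@H]23
F8 | step 9 | silver nitrate complex of triene 16 | C=C1C(=O)O[C@H]2[C@H]1[C@@H](OC(=O)/C(C)=C\C)C/C(C)=C/C=C\C(C)=C\2.[Ag+].[O-][N+](=O)[O-]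
F9 | step 12 | 5β-hydroxy epimer of 22 | C=C1C(=O)O[C@H]2[C@H]1[C@@H](OC(=O)/C(C)=C\C)C[C@@]1(C)O[C@@H]1[C@H]1O[C@H]1C(=C)[C@@H]2O
F10 | step 12 | 5α-chloroacetate of 22 | C=C1C(=O)O[C@H]2[C@H]1[C@@H](OC(=O)/C(C)=C\C)C[C@@]1(C)O[C@@H]1[C@H]1O[C@H]1C(=C)[C@H]2OC(=O)CCl
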